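## Structural features

- The target is an isoflavanone (3-aryl-chroman-4-one). Ring A, a phloroglucinol-type benzene with free hydroxyls at C5 and C7, is fused to ring C (O1, the C2 methylene, C3, the C4 carbonyl). Ring B is attached to C3 through C1′.
- Ring B carries three contiguous substituents of different kinds: a hydroxyl at C2′, an (E)-geranyl chain at C3′ and a methoxy group at C4′.
- The only stereocentre is C3, of S configuration (C4 > C2 > C1′ > H). It has no neighbouring stereocentre, and it is both benzylic and alpha to the C4 ketone, so it epimerises by enolisation under base and, more slowly, under acid.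
- The geranyl chain has two trisubstituted alkenes that do not tolerate strong protic or Lewis acids, electrophilic oxidants or hydrogenation. It also lies ortho to the C2′ phenol, onto which it cyclises under acid.
- The real difficulty is the combination: an enolisable tertiary centre must be set enantioselectively and then carried through the unmasking of three phenols without base, strong acid or hydrogenolysis. In addition, one methyl ether (at O5) must be cleaved while the other (at O4′) is kept.
- The key step exploits the fact that C2 is a methylene between O1 and C3. It is the carbon of an ortho methoxy group of ring A, so a carbene at C3 of an aryl aroyl diazomethane can insert into one of its C–H bonds. This forms C2–C3, closes ring C and creates C3 in one neutral catalytic operation.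

## Logic of the disconnections

**20 from 19 (O7–Si and O2′–Si).** Free phenols are incompatible with the organometallic, diazo-transfer and carbenoid steps. Silyl ethers are the only phenol masks here that leave without hydrogenolysis (alkenes), strong acid (geranyl ortho to O2′) or base (C3). The gain is that every earlier intermediate is non-acidic. The demand is a fluoride source buffered to near neutrality, so that C3–H is not removed.

**19 from 18 (O5–CH3).** The ring A precursor is symmetrical, and the methoxy group that is not consumed in ring closure ends at C5, peri to the C4 carbonyl. A chelating Lewis acid can therefore tell it from the O4′ methyl ether. The gain is that ring A needs no desymmetrisation. The demand is a reagent that cleaves through a chelate, releases no strong protic acid (geranyl) and contains no base (C3). A magnesium iodide reagent is preferred to a boron halide for this reason.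

**18 from 17 (C2–C3, key step).** Cutting this bond removes ring C and the stereocentre at once and leads to an acyclic diazo ketone with two equivalent ortho methoxy groups. The demand is high: a donor/acceptor carbenoid must insert into a primary ether C–H bond through a six-membered transition state with catalyst-controlled facial selectivity, faster than ylide formation, Wolff rearrangement or attack on the alkenes. The protecting groups of 17 are kept as silyl ethers because none offers a C–H bond within five- or six-membered reach of C3.

**17 from 16 (C3=N2).** The methylene of 16 is activated by the ketone and by ring B, so the diazo group can be installed by diazo transfer. The gain is that the carbene precursor comes from an ordinary ketone in one step. The demand is a base strong enough for a hindered, electron-rich benzyl ketone but tolerated by aryl silyl ethers.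

**16 from 15, and 15 from 10 and 12 (C4–C4a, then the C4 oxidation level).** The carbon between the two methoxy groups of 12 is its most acidic position, and because 12 is symmetrical the metalation has no regiochemical issue. The cut is convergent and separates the molecule into a ring A nucleophile (13, tempered as 14) and a ring B aldehyde. The demands are that addition must outrun enolisation of 10, and that the very electron-rich carbinol 15 must be oxidised under buffered, non-acidic conditions.

**10 from 8 by way of 9 (C3–C4).** The aldehyde carbon of 8 becomes C3, and the added carbon becomes C4. The cut is placed here because an ortho-formylation supplies 8 directly, and a one-carbon homologation then gives the arylacetaldehyde. The demand is that the enol ether hydrolysis be mild enough for the aryl silyl ether and the alkenes.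

**8 from 7, and 7 from 6 (O2′–Si, then C1′–C3).** The free phenol of 6 directs formylation to its only open ortho position through a magnesium chelate. It is silylated only after it has done this work. The gain is complete regiocontrol without a second metalation. The demand is silylation of a phenol flanked by two ortho substituents.

**6 from 2 and 3 by way of 4 and 5, and 2 from 1 (C3′–C1″, then the O-acetal).** The ring position between the two oxygens of 2 is uniquely acidic, and 3 delivers the complete chain with its E alkene. The gain is that ring B is reduced to two commercial compounds. The demands are allylation at the primary carbon without allylic transposition, and an acetal that leaves under acid too mild to cyclise the chain onto the phenol.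

**12 from 11 (O7–Si).** The bulky silyl group resists the alkyllithium and blocks its own ortho positions. The demand is only a standard silylation.

## Other disconnections considered

**Alternative 1:** The cut goes through ring B. C1′–C6′ and C2′–C3′ are disconnected, so ring B is a cyclohexane-1,3-dione, A1, which is aromatised afterwards.

- Forward key step: the enolate of the cis-fused chromano-butyrolactone A2 would add to the vinyl ketone A3, made by one-carbon extension of the methyl group of geranylacetone A4. After proton transfer, the ketone enolate on the geranyl-bearing side would attack the lactone carbonyl and release the C4 alkoxide (Michael addition followed by Claisen acyl transfer).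
- In its favour: the 2′-oxygen, 3′-geranyl, 4′-oxygen pattern arises by construction, because the geranyl-bearing carbon lies between the two carbonyls. Ring B then needs neither directed metalation nor protection of a hindered phenol; on this point the alternative is better than the chosen plan. The chain and its E alkene come from a cheap ketone. C3 of A2 stands next to a carbinol and cannot enolise during the basic annulation, which is also better than carrying an enolisable centre.
- Against it here:
  - A1 must be dehydrogenated to a resorcinol (halogenation–elimination, quinone oxidants or Pd/C at high temperature), and all of these threaten two trisubstituted alkenes.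
  - The resorcinol must be methylated at O4′ and not at O2′, and C4 must be oxidised to the ketone.
  - The acetal groups must be removed with acid at a stage where C3 is enolisable and the chain lies ortho to a free phenol.
  - A2 needs its own enantioselective synthesis.
  - The enolate first formed after the Michael step is on the wrong side of the ketone and must equilibrate while the vinyl ketone can polymerise.
- Comparison:
  - Structure: the alternative solves ring B and postpones the adjustments at C3 and C4. The chosen plan takes ring B from routine arene chemistry and solves ring C and C3 together.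
  - Mechanism: the annulation uses classical enolate steps and is the better of the two in precedent, since the C–H insertion is not established. Its aromatisation, however, has no mild solution in this setting.
  - Step economy: four or more operations after the key step plus the synthesis of A2 make it longer than the twelve steps of the chosen route.

**Alternative 2:** The cut removes C2′–C3′, C4′–C5′ and C1′–C2′, so ring B is assembled on a finished chromone.

- Forward key step: Wolff rearrangement of the diazo enone A6 would give a vinylketene. Regioselective [2+2] addition to the ynol ether A7, four-electron opening of the cyclobutenone, six-electron electrocyclisation and tautomerisation (a Danheiser benzannulation) would give the isoflavone A5.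
- In its favour: one step places all substituents of ring B. The polarisation of the ynol ether fixes the methoxy group at C4′, the chain at C3′ and a free hydroxyl at C2′. No protecting group is needed at the hindered O2′, and the reaction class is well precedented. On regiocontrol of ring B and on precedent for the key step the alternative is the better plan.
- Against it here:
  - A5 is planar at C3. The stereocentre must still be made by an enantioselective reduction of the C2=C3 bond in the presence of two other alkenes, for instance transfer hydrogenation with dynamic kinetic resolution and re-oxidation.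
  - A6 is a diazo ketone conjugated to a light-absorbing Michael acceptor.
  - A7 is a skipped enyne that isomerises and hydrates easily.
  - The ketene can be trapped by the phenol it produces.
  - The acetals on O5 and O7 again leave only with acid.
- Comparison:
  - Structure: the alternative solves ring B better and leaves the stereocentre unsolved. The chosen plan does the reverse.
  - Mechanism: a catalyst-free pericyclic cascade stands against a catalyst-controlled carbenoid insertion. The former is more secure, the latter more direct for C3.
  - Step economy: the two are comparable up to the key step. Afterwards the alternative needs about four steps (asymmetric reduction, re-oxidation, deprotection) against two.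

**Alternative 3:** The cut is C8a–O1, made at the carbinol oxidation level.

- Forward key step: the primary alcohol of the bromoaryl silyloxy alcohol A9 would couple with its own aryl bromide under Pd(OAc)2, a bulky biaryl phosphine and Cs2CO3 (Buchwald–Hartwig etherification). This would close ring C to the trans-4-silyloxy-isoflavan A8.
- In its favour: both stereocentres of A9 come from an auxiliary- or catalyst-controlled aldol of predictable sense, so in stereochemical reliability the alternative is better than the chosen plan. C3 stays next to a protected carbinol through every basic step, including the carbonate-mediated coupling. Six-membered ether closure of primary alcohols onto aryl bromides is a known reaction type.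
- Against it here:
  - The palladium alkoxide of a primary alcohol can undergo beta-hydride elimination, which reduces the aryl bromide.
  - Oxidative addition into an electron-rich bromide with two ortho substituents is slow.
  - After the key step, O4 must be desilylated and oxidised (only then does C3 become labile), and three acetal groups must be removed with acid in the presence of the chain and the enolisable centre.
  - The aldol, auxiliary removal, reduction and silylation add steps before the key step.
- Comparison:
  - Structure: a C–O bond is closed in place of a C–C bond, and the stereocentre is set earlier and separately.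
  - Mechanism: established cross-coupling and aldol chemistry stand against an unproven insertion.
  - Step economy: the chosen route is shorter, and its buffered fluoride end-game is gentler than acid cleavage of acetals. Both plans carry the chain from the start and are equal in that respect.

Key step: step 10

## Route

Remark on the chemistry: the sense of induction of Rh2(PTTL)4, dirhodium tetrakis[N-phthaloyl-tert-leucinate], in this insertion cannot be predicted with confidence. The catalyst is used as the enantiomer that delivers the 3S series.

Step 1
Reactants: 1 3-methoxyphenol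
Product: 2 2-(3-methoxyphenoxy)oxane (racemic)
Conditions: DHP, PPTS (cat.), CH2Cl2, rt
Reagents that add atoms: 3,4-dihydro-2H-pyran, C1=COCCC1
Why: Acid-catalysed addition of the phenol to the enol ether (tetrahydropyranylation) is routine; the acetal oxygen later cooperates with the methoxy group in directing lithiation, and the reagent is not an alkylating chloromethyl ether.

Step 2
Reactants: 2 2-(3-methoxyphenoxy)oxane; 3 geranyl bromide
Product: 6 2-[(2E)-3,7-dimethylocta-2,6-dien-1-yl]-3-methoxyphenol, via aryllithium 4 (not isolated), via geranylated oxanyl ether 5 (not isolated)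
Conditions: n-BuLi, THF, 0 °C to rt; CuI (10 mol %), 3, −78 to 0 °C; then MeOH, TsOH·H2O, rt
Reagents that add atoms: none
Why: Directed ortho-metalation removes the proton between the two oxygen substituents, and the aryllithium 4 is allylated by 3 at the primary carbon (copper-assisted SN2) with the E alkene unchanged. The aryl acetal 5 is then cleaved in the same flask by acid-catalysed transacetalisation with methanol, which is too mild to cyclise the chain onto the phenol.

Step 3
Reactants: 6 2-[(2E)-3,7-dimethylocta-2,6-dien-1-yl]-3-methoxyphenol
Product: 7 3-[(2E)-3,7-dimethylocta-2,6-dien-1-yl]-2-hydroxy-4-methoxybenzaldehyde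
Conditions: MgCl2, Et3N, (CH2O)n, MeCN, reflux
Reagents that add atoms: paraformaldehyde (source of formaldehyde), C=O
Why: Casnati–Skattebøl ortho-formylation: formaldehyde is delivered within the magnesium phenoxide chelate to the only free ortho position, and the benzylic alkoxide is oxidised by hydride transfer to a second formaldehyde. The non-acidic medium leaves the alkenes untouched.

Step 4
Reactants: 7 3-[(2E)-3,7-dimethylocta-2,6-dien-1-yl]-2-hydroxy-4-methoxybenzaldehyde
Product: 8 2-[tert-butyl(diphenyl)silyl]oxy-3-[(2E)-3,7-dimethylocta-2,6-dien-1-yl]-4-methoxybenzaldehyde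
Conditions: TBDPSCl, imidazole, DMAP (cat.), DMF, 50 °C
Reagents that add atoms: tert-butyl(chloro)diphenylsilane, CC(C)(C)[Si](Cl)(c1ccccc1)c1ccccc1
Why: Silylation of a phenol made more acidic by the ortho formyl group. This silyl group survives base and dilute acid, offers the later carbenoid no C–H bond within five- or six-membered reach, and leaves with fluoride.

Step 5
Reactants: 8 2-[tert-butyl(diphenyl)silyl]oxy-3-[(2E)-3,7-dimethylocta-2,6-dien-1-yl]-4-methoxybenzaldehyde
Product: 10 2-{2-[tert-butyl(diphenyl)silyl]oxy-3-[(2E)-3,7-dimethylocta-2,6-dien-1-yl]-4-methoxyphenyl}acetaldehyde, via methyl enol ether 9 (not isolated)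
Conditions: Ph3P(CH2OMe)Cl, KN(SiMe3)2, THF, 0 °C to rt; then 2 M HCl, THF, 40 °C
Reagents that add atoms: (methoxymethyl)triphenylphosphonium chloride, [Cl-].COC[P+](c1ccccc1)(c1ccccc1)c1ccccc1; water, O
Why: Wittig methoxymethylenation followed by hydrolysis of the enol ether is the standard one-carbon homologation of an aryl aldehyde to an arylacetaldehyde. The oxaphosphetane pathway avoids a free benzylic alkoxide that could take the silyl group from O2′, and dilute aqueous acid is tolerated by the aryl silyl ether and the trisubstituted alkenes.

Step 6
Reactants: 11 3,5-dimethoxyphenol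
Product: 12 (3,5-dimethoxyphenoxy)tri(propan-2-yl)silane
Conditions: TIPSCl, imidazole, DMF, rt
Reagents that add atoms: chlorotri(propan-2-yl)silane, CC(C)[Si](Cl)(C(C)C)C(C)C
Why: Standard silylation of an unhindered phenol. The bulky silyl ether resists n-BuLi and shields its own ortho positions, so lithiation in step 7 can only occur between the two methoxy groups.

Step 7
Reactants: 12 (3,5-dimethoxyphenoxy)tri(propan-2-yl)silane; 10 2-{2-[tert-butyl(diphenyl)silyl]oxy-3-[(2E)-3,7-dimethylocta-2,6-dien-1-yl]-4-methoxyphenyl}acetaldehyde
Product: 15 rac-2-{2-[tert-butyl(diphenyl)silyl]oxy-3-[(2E)-3,7-dimethylocta-2,6-dien-1-yl]-4-methoxyphenyl}-1-{2,6-dimethoxy-4-[tri(propan-2-yl)silyl]oxyphenyl}ethan-1-ol, via aryllithium 13 (not isolated), via arylcerium dichloride 14 (not isolated)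
Conditions: 12, n-BuLi, THF, 0 °C to rt; CeCl3, −78 °C; 10, −78 °C; aq. NaHCO3
Reagents that add atoms: none
Why: Directed ortho-metalation between two methoxy groups gives 13, and transmetalation to the less basic, more oxophilic organocerium 14 lets 1,2-addition outrun enolisation of the arylacetaldehyde. The carbinol centre forms as a racemate, which does not matter because it is oxidised in step 8.

Step 8
Reactants: 15 rac-2-{2-[tert-butyl(diphenyl)silyl]oxy-3-[(2E)-3,7-dimethylocta-2,6-dien-1-yl]-4-methoxyphenyl}-1-{2,6-dimethoxy-4-[tri(propan-2-yl)silyl]oxyphenyl}ethan-1-ol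
Product: 16 2-{2-[tert-butyl(diphenyl)silyl]oxy-3-[(2E)-3,7-dimethylocta-2,6-dien-1-yl]-4-methoxyphenyl}-1-{2,6-dimethoxy-4-[tri(propan-2-yl)silyl]oxyphenyl}ethan-1-one
Conditions: Dess–Martin periodinane, NaHCO3, CH2Cl2, 0 °C to rt
Reagents that add atoms: none
Why: Dess–Martin oxidation of a secondary benzylic alcohol. The bicarbonate buffer prevents ionisation of the very electron-rich carbinol, and the alkenes and silyl ethers are inert to the reagent.

Step 9
Reactants: 16 2-{2-[tert-butyl(diphenyl)silyl]oxy-3-[(2E)-3,7-dimethylocta-2,6-dien-1-yl]-4-methoxyphenyl}-1-{2,6-dimethoxy-4-[tri(propan-2-yl)silyl]oxyphenyl}ethan-1-one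
Product: 17 2-{2-[tert-butyl(diphenyl)silyl]oxy-3-[(2E)-3,7-dimethylocta-2,6-dien-1-yl]-4-methoxyphenyl}-2-diazo-1-{2,6-dimethoxy-4-[tri(propan-2-yl)silyl]oxyphenyl}ethan-1-one
Conditions: p-ABSA, DBU, MeCN, 0 °C to rt
Reagents that add atoms: 4-acetamidobenzenesulfonyl azide, CC(=O)Nc1ccc(cc1)S(=O)(=O)N=[N+]=[N-]
Why: Regitz diazo transfer to a methylene activated by the ketone and by ring B: the enolate attacks the terminal nitrogen of the sulfonyl azide and the adduct fragments to the diazo ketone and the sulfonamide. This azide is chosen as the safer transfer reagent.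

Step 10
Reactants: 17 2-{2-[tert-butyl(diphenyl)silyl]oxy-3-[(2E)-3,7-dimethylocta-2,6-dien-1-yl]-4-methoxyphenyl}-2-diazo-1-{2,6-dimethoxy-4-[tri(propan-2-yl)silyl]oxyphenyl}ethan-1-one
Product: 18 (3S)-3-{2-[tert-butyl(diphenyl)silyl]oxy-3-[(2E)-3,7-dimethylocta-2,6-dien-1-yl]-4-methoxyphenyl}-5-methoxy-7-[tri(propan-2-yl)silyl]oxy-2,3-dihydro-4H-chromen-4-one
Conditions: Rh2(PTTL)4 (2 mol %, antipode chosen for 3S), PhCF3, 4 Å MS, rt, slow addition of 17 at high dilution
Reagents that add atoms: none
Why: Proposed new method: loss of N2 from 17 at an axial site of the dirhodium carboxylate gives a donor/acceptor carbenoid at C3 (ring B as donor, the C4 aroyl group as acceptor); because the aroyl group with two ortho substituents is twisted out of the plane of ring A, one ortho methoxy group lies over the carbenoid carbon, and hydride-like transfer from that methyl group with simultaneous C2–C3 bond formation (concerted, asynchronous three-centre insertion) releases the catalyst. Ring C is closed as a six-membered ring by 1,6-C–H insertion through a cyclic transition state made of C3, C4, C4a, C8a, O1 and C2. The closest known reaction type is the dirhodium-carboxylate-catalysed intramolecular insertion of 2-alkoxyaryl diazo ketones to chroman-4-ones and of ortho-alkoxy aryldiazoacetates to dihydrobenzofurans, where the C–H bond is secondary and next to oxygen; insertion of an alpha-aryl-alpha-diazo ketone carbenoid into the primary C–H bond of an aryl methyl ether has not been shown. The single new stereocentre C3 is the former carbenoid carbon: its configuration depends on which face accepts the hydride, and this is decided by the chiral pocket of the four phthalimido tert-leucinate ligands (catalyst control, since 17 has no stereogenic element). The step needs chemoselection over Wolff rearrangement, over oxonium ylide formation with [1,2]-methyl shift, and over reaction with the geranyl alkenes. This is secured by the donor aryl group, which makes the carbenoid less electrophilic; by the two equivalent ether-activated methyl groups being the only sp3 C–H bonds within six-membered reach (the chain is meta to C1′ and cannot reach C3, and the silyl groups offer only seven-membered reach); and by slow addition at high dilution. The neutral aprotic medium should not enolise C3 of 18.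

Step 11
Reactants: 18 (3S)-3-{2-[tert-butyl(diphenyl)silyl]oxy-3-[(2E)-3,7-dimethylocta-2,6-dien-1-yl]-4-methoxyphenyl}-5-methoxy-7-[tri(propan-2-yl)silyl]oxy-2,3-dihydro-4H-chromen-4-one
Product: 19 (3S)-3-{2-[tert-butyl(diphenyl)silyl]oxy-3-[(2E)-3,7-dimethylocta-2,6-dien-1-yl]-4-methoxyphenyl}-5-hydroxy-7-[tri(propan-2-yl)silyl]oxy-2,3-dihydro-4H-chromen-4-one
Conditions: MgI2·OEt2, THF, 45 °C; aqueous work-up
Reagents that add atoms: none
Why: Chelation-controlled ether cleavage: magnesium is held between the C4 carbonyl oxygen and O5 and activates only that methyl group for SN2 attack by iodide, while the O4′ methyl ether has no such chelate. The medium contains neither strong protic acid nor a base able to enolise C3, so the configuration set in step 10 should be kept.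

Step 12
Reactants: 19 (3S)-3-{2-[tert-butyl(diphenyl)silyl]oxy-3-[(2E)-3,7-dimethylocta-2,6-dien-1-yl]-4-methoxyphenyl}-5-hydroxy-7-[tri(propan-2-yl)silyl]oxy-2,3-dihydro-4H-chromen-4-one
Product: 20 (3S)-3-{3-[(2E)-3,7-dimethylocta-2,6-dien-1-yl]-2-hydroxy-4-methoxyphenyl}-5,7-dihydroxy-2,3-dihydro-4H-chromen-4-one
Conditions: Bu4NF, AcOH (1:1), THF, 0 °C
Reagents that add atoms: none
Why: Fluoride cleaves both aryl silyl ethers, driven by the Si–F bond and the good phenoxide leaving groups. Buffering with acetic acid keeps the medium near neutral, so the C3–H (benzylic and alpha to C4) is not removed and the chain is not protonated.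

## Compound list

1 | 3-methoxyphenol | COc1cccc(O)c1 | starting material
2 | 2-(3-methoxyphenoxy)oxane (racemic) | COc1cccc(OC2CCCCO2)c1 | intermediate
3 | geranyl bromide, (2E)-1-bromo-3,7-dimethylocta-2,6-diene | BrC/C=C(\C)CCC=C(C)C | starting material
4 | [2-methoxy-6-(oxan-2-yloxy)phenyl]lithium | [Li]c1c(OC)cccc1OC1CCCCO1 | intermediate (not isolated)
5 | 2-{2-[(2E)-3,7-dimethylocta-2,6-dien-1-yl]-3-methoxyphenoxy}oxane (racemic) | COc1cccc(OC2CCCCO2)c1C/C=C(\C)CCC=C(C)C | intermediate (not isolated)
6 | 2-[(2E)-3,7-dimethylocta-2,6-dien-1-yl]-3-methoxyphenol | COc1cccc(O)c1C/C=C(\C)CCC=C(C)C | intermediate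
7 | 3-[(2E)-3,7-dimethylocta-2,6-dien-1-yl]-2-hydroxy-4-methoxybenzaldehyde | COc1ccc(C=O)c(O)c1C/C=C(\C)CCC=C(C)C | intermediate
8 | 2-[tert-butyl(diphenyl)silyl]oxy-3-[(2E)-3,7-dimethylocta-2,6-dien-1-yl]-4-methoxybenzaldehyde | COc1ccc(C=O)c(O[Si](c2ccccc2)(c2ccccc2)C(C)(C)C)c1C/C=C(\C)CCC=C(C)C | intermediate
9 | tert-butyl{2-[(2E)-3,7-dimethylocta-2,6-dien-1-yl]-3-methoxy-6-(2-methoxyethenyl)phenoxy}diphenylsilane (mixture of enol ether isomers) | COC=Cc1ccc(OC)c(C/C=C(\C)CCC=C(C)C)c1O[Si](c1ccccc1)(c1ccccc1)C(C)(C)C | intermediate (not isolated)
10 | 2-{2-[tert-butyl(diphenyl)silyl]oxy-3-[(2E)-3,7-dimethylocta-2,6-dien-1-yl]-4-methoxyphenyl}acetaldehyde | COc1ccc(CC=O)c(O[Si](c2ccccc2)(c2ccccc2)C(C)(C)C)c1C/C=C(\C)CCC=C(C)C | intermediate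
11 | 3,5-dimethoxyphenol | COc1cc(O)cc(OC)c1 | starting material
12 | (3,5-dimethoxyphenoxy)tri(propan-2-yl)silane | COc1cc(O[Si](C(C)C)(C(C)C)C(C)C)cc(OC)c1 | intermediate
13 | {2,6-dimethoxy-4-[tri(propan-2-yl)silyl]oxyphenyl}lithium | [Li]c1c(OC)cc(O[Si](C(C)C)(C(C)C)C(C)C)cc1OC | intermediate (not isolated)
14 | dichloro{2,6-dimethoxy-4-[tri(propan-2-yl)silyl]oxyphenyl}cerium | Cl[Ce](Cl)c1c(OC)cc(O[Si](C(C)C)(C(C)C)C(C)C)cc1OC | intermediate (not isolated)
15 | rac-2-{2-[tert-butyl(diphenyl)silyl]oxy-3-[(2E)-3,7-dimethylocta-2,6-dien-1-yl]-4-methoxyphenyl}-1-{2,6-dimethoxy-4-[tri(propan-2-yl)silyl]oxyphenyl}ethan-1-ol | COc1cc(O[Si](C(C)C)(C(C)C)C(C)C)cc(OC)c1C(O)Cc1ccc(OC)c(C/C=C(\C)CCC=C(C)C)c1O[Si](c1ccccc1)(c1ccccc1)C(C)(C)C | intermediate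
16 | 2-{2-[tert-butyl(diphenyl)silyl]oxy-3-[(2E)-3,7-dimethylocta-2,6-dien-1-yl]-4-methoxyphenyl}-1-{2,6-dimethoxy-4-[tri(propan-2-yl)silyl]oxyphenyl}ethan-1-one | COc1cc(O[Si](C(C)C)(C(C)C)C(C)C)cc(OC)c1C(=O)Cc1ccc(OC)c(C/C=C(\C)CCC=C(C)C)c1O[Si](c1ccccc1)(c1ccccc1)C(C)(C)C | intermediate
17 | 2-{2-[tert-butyl(diphenyl)silyl]oxy-3-[(2E)-3,7-dimethylocta-2,6-dien-1-yl]-4-methoxyphenyl}-2-diazo-1-{2,6-dimethoxy-4-[tri(propan-2-yl)silyl]oxyphenyl}ethan-1-one | COc1cc(O[Si](C(C)C)(C(C)C)C(C)C)cc(OC)c1C(=O)C(=[N+]=[N-])c1ccc(OC)c(C/C=C(\C)CCC=C(C)C)c1O[Si](c1ccccc1)(c1ccccc1)C(C)(C)C | intermediate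
18 | (3S)-3-{2-[tert-butyl(diphenyl)silyl]oxy-3-[(2E)-3,7-dimethylocta-2,6-dien-1-yl]-4-methoxyphenyl}-5-methoxy-7-[tri(propan-2-yl)silyl]oxy-2,3-dihydro-4H-chromen-4-one | COc1ccc([C@H]2COc3cc(O[Si](C(C)C)(C(C)C)C(C)C)cc(OC)c3C2=O)c(O[Si](c2ccccc2)(c2ccccc2)C(C)(C)C)c1C/C=C(\C)CCC=C(C)C | intermediate
19 | (3S)-3-{2-[tert-butyl(diphenyl)silyl]oxy-3-[(2E)-3,7-dimethylocta-2,6-dien-1-yl]-4-methoxyphenyl}-5-hydroxy-7-[tri(propan-2-yl)silyl]oxy-2,3-dihydro-4H-chromen-4-one | COc1ccc([C@H]2COc3cc(O[Si](C(C)C)(C(C)C)C(C)C)cc(O)c3C2=O)c(O[Si](c2ccccc2)(c2ccccc2)C(C)(C)C)c1C/C=C(\C)CCC=C(C)C | intermediate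
20 | (3S)-3-{3-[(2E)-3,7-dimethylocta-2,6-dien-1-yl]-2-hydroxy-4-methoxyphenyl}-5,7-dihydroxy-2,3-dihydro-4H-chromen-4-one | COc1ccc([C@H]2COc3cc(O)cc(O)c3C2=O)c(O)c1C/C=C(\C)CCC=C(C)C | target

## Step count and least certain steps

Total step count: 12. Longest linear sequence: 11 (steps 1 to 5 and 7 to 12, from 1). Step 6 is the one-step ring A branch.

**Step 10 (key step).**
- What may go wrong: the carbenoid may be diverted into faster channels. These are attack of the methoxy oxygen on the carbenoid carbon to give a five-membered oxonium ylide that collapses by [1,2]-methyl shift, Wolff rearrangement to a ketene, and bimolecular reaction with the alkenes of another molecule. The insertion may also occur with poor facial selectivity.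
- Why: a primary C–H bond of an aryl methyl ether is only weakly hydridic, since the oxygen lone pair is shared with ring A. The stereocentre arises at the carbenoid carbon alone, where ligand control is least documented.
- Fallback (known chemistry), from 16, rejoining at 18:
  - Chelation-controlled mono-demethylation of 16 with MgI2·OEt2 (no stereocentre is present yet) should give 2-{2-[tert-butyl(diphenyl)silyl]oxy-3-geranyl-4-methoxyphenyl}-1-{2-hydroxy-6-methoxy-4-[tri(propan-2-yl)silyl]oxyphenyl}ethan-1-one F1.
  - Heating F1 with paraformaldehyde and diethylamine (alpha-methylenation, then oxa-Michael closure, the usual isoflavanone synthesis from 2-hydroxydeoxybenzoins) should give the racemic form of 18, racemic isoflavanone F2.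
  - Transfer hydrogenation of F2 with RuCl[(S,S)-TsDPEN](p-cymene), or its enantiomer, whichever leads to the 3S series, in HCO2H/Et3N should give the cis-(3S,4S)-isoflavan-4-ol F3. Under these conditions C3 equilibrates through the enol while one enantiomer is reduced faster (dynamic kinetic resolution).
  - Buffered Dess–Martin oxidation of F3 restores the ketone without touching C3 and delivers 18.

**Step 11.**
- What may go wrong: erosion of configuration at C3 by enolisation of the magnesium-bound ketone during the warm reaction, incomplete discrimination between the two methyl ethers, or attack of iodide-derived acid on the alkenes at work-up.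
- Why: coordination of the Lewis acid at C4 makes C3–H more acidic at the very stage where the centre is already set.
- Fallback, from 16, rejoining at 20 (demethylation is moved ahead of the stereocentre):
  - 16 is mono-demethylated as in the first fallback to the hydroxy ketone F1.
  - The freed phenol is silylated with TIPSOTf and 2,6-lutidine to 2-{2-[tert-butyl(diphenyl)silyl]oxy-3-geranyl-4-methoxyphenyl}-1-{2-methoxy-4,6-bis[tri(propan-2-yl)silyloxy]phenyl}ethan-1-one F4.
  - Diazo transfer as in step 9 gives the corresponding diazo ketone F5.
  - Insertion under the conditions of step 10 into the single remaining methoxy group gives the (3S)-5,7-bis[tri(propan-2-yl)silyloxy] isoflavanone F6.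
  - The buffered fluoride of step 12 removes all three silyl groups and gives 20. The stereocentre then never meets a Lewis acid.

**Step 7.**
- What may go wrong: proton transfer from the acidic benzylic alpha position of the aldehyde (enolisation and self-aldol) instead of addition, migration of the silyl group from O2′ to the new alkoxide, and ionisation of the electron-rich carbinol with dehydration during work-up.
- Why: the nucleophile is hindered by two ortho methoxy groups and the electrophile is an arylacetaldehyde.
- Fallback, from 10, rejoining at 16 (skipping 15):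
  - Pinnick oxidation of 10 (NaClO2, NaH2PO4, excess 2-methylbut-2-ene) should give 2-{2-[tert-butyl(diphenyl)silyl]oxy-3-geranyl-4-methoxyphenyl}acetic acid F7.
  - Carbodiimide coupling with N,O-dimethylhydroxylamine should give the Weinreb amide F8.
  - Addition of the aryllithium 13 to F8 gives the ketone 16 directly through the stable chelated adduct. The amide is far less prone to alpha-deprotonation than the aldehyde, and no acid-labile carbinol is formed.

**Step 9.**
- What may go wrong: slow or incomplete deprotonation and transfer, and base-induced loss of an aryl silyl ether (above all the one para to the ketone) on prolonged exposure to DBU.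
- Why: the methylene is attached to an electron-rich ring and flanked by two aryl groups with ortho substituents.
- Fallback, from 16, rejoining at 17 (activation before transfer):
  - The enolate of 16 is formed irreversibly with LiN(SiMe3)2 at −78 °C and acylated with 2,2,2-trifluoroethyl trifluoroacetate to the 4,4,4-trifluoro-1,3-diketone F9.
  - Detrifluoroacetylative diazo transfer with the same sulfonyl azide and Et3N in wet MeCN then gives 17 under much milder basic conditions.

## Further compounds

F1 | step 10 | 2-{2-[tert-butyl(diphenyl)silyl]oxy-3-[(2E)-3,7-dimethylocta-2,6-dien-1-yl]-4-methoxyphenyl}-1-{2-hydroxy-6-methoxy-4-[tri(propan-2-yl)silyl]oxyphenyl}ethan-1-one | COc1cc(O[Si](C(C)C)(C(C)C)C(C)C)cc(O)c1C(=O)Cc1ccc(OC)c(C/C=C(\C)CCC=C(C)C)c1O[Si](c1ccccc1)(c1ccccc1)C(C)(C)C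
F2 | step 10 | rac-3-{2-[tert-butyl(diphenyl)silyl]oxy-3-[(2E)-3,7-dimethylocta-2,6-dien-1-yl]-4-methoxyphenyl}-5-methoxy-7-[tri(propan-2-yl)silyl]oxy-2,3-dihydro-4H-chromen-4-one | COc1ccc(C2COc3cc(O[Si](C(C)C)(C(C)C)C(C)C)cc(OC)c3C2=O)c(O[Si](c2ccccc2)(c2ccccc2)C(C)(C)C)c1C/C=C(\C)CCC=C(C)C
F3 | step 10 | (3S,4S)-3-{2-[tert-butyl(diphenyl)silyl]oxy-3-[(2E)-3,7-dimethylocta-2,6-dien-1-yl]-4-methoxyphenyl}-5-methoxy-7-[tri(propan-2-yl)silyl]oxy-3,4-dihydro-2H-chromen-4-ol (cis) | COc1ccc([C@H]2COc3cc(O[Si](C(C)C)(C(C)C)C(C)C)cc(OC)c3[C@H]2O)c(O[Si](c2ccccc2)(c2ccccc2)C(C)(C)C)c1C/C=C(\C)CCC=C(C)C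
F4 | step 11 | 2-{2-[tert-butyl(diphenyl)silyl]oxy-3-[(2E)-3,7-dimethylocta-2,6-dien-1-yl]-4-methoxyphenyl}-1-{2-methoxy-4,6-bis[tri(propan-2-yl)silyloxy]phenyl}ethan-1-one | COc1cc(O[Si](C(C)C)(C(C)C)C(C)C)cc(O[Si](C(C)C)(C(C)C)C(C)C)c1C(=O)Cc1ccc(OC)c(C/C=C(\C)CCC=C(C)C)c1O[Si](c1ccccc1)(c1ccccc1)C(C)(C)C
F5 | step 11 | 2-{2-[tert-butyl(diphenyl)silyl]oxy-3-[(2E)-3,7-dimethylocta-2,6-dien-1-yl]-4-methoxyphenyl}-2-diazo-1-{2-methoxy-4,6-bis[tri(propan-2-yl)silyloxy]phenyl}ethan-1-one | COc1cc(O[Si](C(C)C)(C(C)C)C(C)C)cc(O[Si](C(C)C)(C(C)C)C(C)C)c1C(=O)C(=[N+]=[N-])c1ccc(OC)c(C/C=C(\C)CCC=C(C)C)c1O[Si](c1ccccc1)(c1ccccc1)C(C)(C)C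
F6 | step 11 | (3S)-3-{2-[tert-butyl(diphenyl)silyl]oxy-3-[(2E)-3,7-dimethylocta-2,6-dien-1-yl]-4-methoxyphenyl}-5,7-bis[tri(propan-2-yl)silyloxy]-2,3-dihydro-4H-chromen-4-one | COc1ccc([C@H]2COc3cc(O[Si](C(C)C)(C(C)C)C(C)C)cc(O[Si](C(C)C)(C(C)C)C(C)C)c3C2=O)c(O[Si](c2ccccc2)(c2ccccc2)C(C)(C)C)c1C/C=C(\C)CCC=C(C)C
F7 | step 7 | 2-{2-[tert-butyl(diphenyl)silyl]oxy-3-[(2E)-3,7-dimethylocta-2,6-dien-1-yl]-4-methoxyphenyl}acetic acid | COc1ccc(CC(=O)O)c(O[Si](c2ccccc2)(c2ccccc2)C(C)(C)C)c1C/C=C(\C)CCC=C(C)C
F8 | step 7 | 2-{2-[tert-butyl(diphenyl)silyl]oxy-3-[(2E)-3,7-dimethylocta-2,6-dien-1-yl]-4-methoxyphenyl}-N-methoxy-N-methylacetamide | COc1ccc(CC(=O)N(C)OC)c(O[Si](c2ccccc2)(c2ccccc2)C(C)(C)C)c1C/C=C(\C)CCC=C(C)C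
F9 | step 9 | 2-{2-[tert-butyl(diphenyl)silyl]oxy-3-[(2E)-3,7-dimethylocta-2,6-dien-1-yl]-4-methoxyphenyl}-1-{2,6-dimethoxy-4-[tri(propan-2-yl)silyl]oxyphenyl}-4,4,4-trifluorobutane-1,3-dione (racemic) | COc1cc(O[Si](C(C)C)(C(C)C)C(C)C)cc(OC)c1C(=O)C(C(=O)C(F)(F)F)c1ccc(OC)c(C/C=C(\C)CCC=C(C)C)c1O[Si](c1ccccc1)(c1ccccc1)C(C)(C)C
A1 | alternative 1 | 2-[(2E)-3,7-dimethylocta-2,6-dien-1-yl]-4-[cis-4-hydroxy-5,7-bis(methoxymethoxy)-3,4-dihydro-2H-chromen-3-yl]cyclohexane-1,3-dione (dione-ring centres unassigned) | O=C1CCC([C@H]2COc3cc(OCOC)cc(OCOC)c3[C@H]2O)C(=O)C1C/C=C(\C)CCC=C(C)C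
A2 | alternative 1 | cis-7,9-bis(methoxymethoxy)-3,3a,4,9b-tetrahydro-2H-furo[3,2-c]chromen-2-one | O=C1C[C@H]2COc3cc(OCOC)cc(OCOC)c3[C@H]2O1
A3 | alternative 1 | (6E)-7,11-dimethyldodeca-1,6,10-trien-3-one | C=CC(=O)CC/C=C(\C)CCC=C(C)C
A4 | alternative 1 | geranylacetone, (5E)-6,10-dimethylundeca-5,9-dien-2-one | CC(=O)CC/C=C(\C)CCC=C(C)C
A5 | alternative 2 | 3-{3-[(2E)-3,7-dimethylocta-2,6-dien-1-yl]-2-hydroxy-4-methoxyphenyl}-5,7-bis(methoxymethoxy)-4H-chromen-4-one | COc1ccc(-c2coc3cc(OCOC)cc(OCOC)c3c2=O)c(O)c1C/C=C(\C)CCC=C(C)C
A6 | alternative 2 | (3E)-4-[5,7-bis(methoxymethoxy)-4-oxo-4H-chromen-3-yl]-1-diazobut-3-en-2-one | [N-]=[N+]=CC(=O)/C=C/c1coc2cc(OCOC)cc(OCOC)c2c1=O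
A7 | alternative 2 | (4E)-1-methoxy-5,9-dimethyldeca-4,8-dien-1-yne | COC#CC/C=C(\C)CCC=C(C)C
A8 | alternative 3 | (3S,4R)-4-[tert-butyl(dimethyl)silyl]oxy-3-{3-[(2E)-3,7-dimethylocta-2,6-dien-1-yl]-4-methoxy-2-(methoxymethoxy)phenyl}-5,7-bis(methoxymethoxy)-3,4-dihydro-2H-chromene (trans) | COc1ccc([C@H]2COc3cc(OCOC)cc(OCOC)c3[C@@H]2O[Si](C)(C)C(C)(C)C)c(OCOC)c1C/C=C(\C)CCC=C(C)C
A9 | alternative 3 | (2S,3R)-3-[2-bromo-4,6-bis(methoxymethoxy)phenyl]-3-[tert-butyl(dimethyl)silyl]oxy-2-{3-[(2E)-3,7-dimethylocta-2,6-dien-1-yl]-4-methoxy-2-(methoxymethoxy)phenyl}propan-1-ol | COc1ccc([C@@H](CO)[C@@H](O[Si](C)(C)C(C)(C)C)c2c(Br)cc(OCOC)cc2OCOC)c(OCOC)c1C/C=C(\C)CCC=C(C)C
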